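Prostanoid numbering is used throughout (C1 is the carboxyl carbon).

## The problem

Prostaglandin F1α (12) is a C20 hydroxy acid on one cyclopentane (C8–C12), so the task is to place two chains and two hydroxyls around a five-membered ring and a third hydroxyl far out on a chain. Four ring carbons (C8, C9, C11, C12) and C15 are stereogenic: the hydroxyls at C9 and C11 are cis, the saturated C1–C7 acid chain at C8 shares their face, and the (13E)-alkenyl chain at C12, which carries the 15S alcohol, is trans to it. The ring centres can instruct one another, since trans chains are the relaxed arrangement and a cis-1,3-diol can be delivered from one face. C15, however, is insulated from C12 by a trans alkene and in ordinary chemistry needs its own source of chirality. The target tolerates mild reagents but not strong acid (the allylic alcohol ionizes), and its free acid and three hydroxyls invite protecting-group traffic that a short route must avoid. The economical precursors are more fragile than the target: skipped polyynes isomerize to allenes under base, skipped cis-polyenes autoxidize at their doubly allylic methylenes, and a 9,11-peroxide has a weak O–O bond that base or heat converts into β-hydroxy ketones. The enabling feature is the oxidation pattern read along the unbranched C20 chain: the ring bond C8–C12 and the oxygens on C9, C11 and C15 all fall on alkene carbons of an all-cis 8,11,14-triene acid, the cis-diol being a reduced O–O bridge between C9 and C11 across a 2,3-dioxabicyclo[2.2.1]heptane and the 13E-en-15-ol the trace of oxygenating an allyl terminus. An achiral, acyclic acid can therefore be folded into the complete stereoarray by two molecules of dioxygen, provided a catalyst dictates the fold, and the cyclooxygenase enzyme does that.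

## Retrosynthesis

**12 to 11.** No carbon–carbon bond is cut; the O–H bonds at C9 and C11 are joined back into one O–O bond, which makes prostaglandin H1 (11) the immediate precursor. The neighbouring choice, a C9 ketone reduced at the end, would leave a facial-selectivity question at C9, whereas a peroxide bridge can only span the ring cis. The forward step must be a two-electron reduction that is neutral and faster than the base-induced isomerization of the bridge.

**11 to 9 (through 10).** Here the ring bond C8–C12 and the C–O bonds at C9, C11 and C15 are cut together, the C15 oxygen being traced back to the hydroperoxide of prostaglandin G1 (10). Cutting C12–C13 or C7–C8 instead would leave a chiral cyclopentane still to be made. This cut removes both rings and all five stereocentres at once and arrives at the achiral acid 9. The forward reaction must remove one particular hydrogen out of four doubly allylic ones, add dioxygen twice with absolute facial control and close the carbocycle with trans chains, which only the enzyme is known to do.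

**9 to 8 to 7.** The skeleton stays intact: the acid is masked as its methyl ester 8 and the three cis alkenes are read as the alkynes of triyne ester 7. Against three separate cis-selective olefinations, the alkyne route lets the chain be joined by substitution at propargylic carbons and sets all three geometries in one syn-hydrogenation. The forward step has to stop cleanly at the triene, because the enzyme discriminates against E and over-reduced isomers.

**7 to 4 + 6.** The C9–C10 bond, between an alkyne terminus and a propargylic methylene, is cut to give chloride 4 (C10–C20) and alkynoate 6 (C1–C9). The ester 6 comes from acid 5, masked so that the carboxylate is not alkylated by the propargylic halide. Cutting C12–C13 first would be equally valid on paper. Putting the valuable ester in the second coupling lets the four-carbon linchpin be spent in excess on the cheaper, volatile partner. The forward coupling needs a base mild enough to leave the doubly propargylic methylenes alone.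

**4 to 1 + 2 (through 3).** The C13–C14 bond is cut to give hept-1-yne (1) and 1,4-dichlorobut-2-yne (2), the nucleophile being the alkynyl Grignard reagent 3. Compound 2 has two identical electrophilic ends, so the forward step must hold at mono-substitution, which an excess of 2 and copper catalysis should secure.

## Roads not taken

**Alternative 1:** The ring is cut at C10–C11. In the forward sense Rh2(OAc)4 converts the acyclic α-diazoketone A2 into a C10 carbenoid, which inserts into a C–H bond of the silyloxymethyl arm and closes the cyclopentanone A1.
- Merits: A1 already holds C8, C11 and C12 in the right relation and carries the saturated acid chain. The route is fully chemical, scalable and open to analogues, and it avoids any labile peroxide. In throughput and independence from a biocatalyst it is better than the chosen plan.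
- Weak points: the carbenoid must choose the silyloxymethyl arm over the acetoxymethyl arm (both sit in a 1,5 relation) and over the chain C6–H, and between two diastereotopic hydrogens to set C11. Selectivity therefore rests on electronic tuning of two protecting groups. After A1 the C9 ketone has to be reduced from the correct face, and the whole lower chain is still missing: deprotection, oxidation, olefination and a reagent-controlled reduction at C15.
- Comparison: with the enantioselective preparation of A2 the count is roughly twice that of the chosen plan. The chosen plan sets against this all five centres in one step from an achiral acid and a single protecting group (a methyl ester) in the whole route.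

**Alternative 2:** The ring is cut at C8–C9 and C11=C12. Two molecules of butanedial A4 are joined by an (S)-proline aldol reaction and an amine-salt aldol condensation to give the cis-fused bicyclic enal lactol A3.
- Merits: A3 is an enantioenriched core from a commodity dialdehyde in one operation. The lower chain enters at C12 by conjugate addition, the enal carbon is excised to unveil the C11 oxygen, and a Wittig reaction on the lactol adds C1–C5. This is a very short and scalable logic, comparable in length to the chosen plan and better in throughput.
- Weak points: the dimerization competes with oligomerization of A4. C15 must be bought with a separately made enantiopure side chain. The Wittig opening necessarily leaves a cis C5=C6 alkene, which is the 2-series; the 1-series target then needs that alkene hydrogenated selectively beside the trans C13=C14 alkene, or a redesigned upper-chain installation.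
- Comparison: the chosen plan has the saturated upper chain built into its substrate, takes C15 from the same catalyst as the ring, and needs no hydroxyl protection.

**Alternative 3:** The cuts are C7–C8 and C12–C13. Bu3SnH and a radical initiator turn the iodoacetal A6 into a C7 radical that closes onto C8 of the cyclopentene. The C12 radical so formed adds to the silyl enone A7 and gives the bicyclic acetal A5.
- Merits: two carbon–carbon bonds form in one step. C8 and C12 are relayed from the two oxygen-bearing centres of one enantiopure cyclopentenol: the cis ring fusion is enforced by the tether and the trap enters trans to it. The chemistry is preparatively robust and better than the chosen plan in material throughput.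
- Weak points: stoichiometric tin, and competition between trapping by A7 and premature hydrogen transfer. Several steps follow: regiospecific unveiling of the C13=C14 enone from the α-silyl ketone, reagent-controlled C15 reduction, acetal hydrolysis and a Wittig reaction. The Wittig step again delivers the C5=C6 alkene of the 2-series, so the same selective saturation is needed as in Alternative 2.
- Comparison: the chosen plan is shorter, free of tin and protecting groups, and does not need a separate solution for C15.

Key step: step 6

Assumption: purified ovine prostaglandin endoperoxide H synthase 1 is treated as a purchasable biocatalyst, not as a starting material. Compound 9 is itself an article of commerce, so steps 1 to 5 may be replaced by purchase without changing the route.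

## Route

Step 1
Reactants: 1 hept-1-yne; 2 1,4-dichlorobut-2-yne
Product: 4 1-chloroundeca-2,5-diyne, via hept-1-ynylmagnesium bromide 3 (not isolated)
Conditions: EtMgBr, THF, 0 to 40 °C; then CuCl (5 mol %), 2 (4 equiv), THF, 50 °C; excess 2 removed by distillation
Reagents that add atoms: none
Why: Copper-catalysed substitution of a primary propargylic chloride by an alkynyl Grignard reagent, the classical entry to 1,4-diynes; the excess of the symmetrical bis-electrophile should hold the reaction at mono-substitution, and monovalent copper favours direct displacement over the allene-forming SN2′ path.

Step 2
Reactants: 5 non-8-ynoic acid
Product: 6 methyl non-8-ynoate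
Conditions: MeOH, H2SO4 (cat.), reflux
Reagents that add atoms: methanol, CO
Why: Fischer esterification; the terminal alkyne is inert to catalytic acid, and the ester keeps the carboxylate from being alkylated by the propargylic halide in step 3.

Step 3
Reactants: 4 1-chloroundeca-2,5-diyne; 6 methyl non-8-ynoate
Product: 7 methyl icosa-8,11,14-triynoate
Conditions: CuI, NaI, Cs2CO3, DMF, rt, argon, dark
Reagents that add atoms: none
Why: Copper-mediated alkynylation of a propargylic halide under carbonate base; the chloride is exchanged in the flask for iodide (Finkelstein), the copper acetylide of 6 displaces it, and the mild base should leave the doubly propargylic methylenes and the ester untouched.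

Step 4
Reactants: 7 methyl icosa-8,11,14-triynoate
Product: 8 methyl (8Z,11Z,14Z)-icosa-8,11,14-trienoate
Conditions: H2 (1 atm), Pd/CaCO3 poisoned with Pb(OAc)2, quinoline, EtOAc, 10 °C, stopped at 3 equiv H2; chromatography on AgNO3-impregnated silica
Reagents that add atoms: none
Why: Lindlar semi-hydrogenation; syn delivery of hydrogen on the poisoned palladium surface turns each alkyne into the Z alkene, and lead and quinoline slow further reduction. Argentation chromatography removes E and over-reduced material, which matters because the enzyme of step 6 accepts only the all-cis triene.

Step 5
Reactants: 8 methyl (8Z,11Z,14Z)-icosa-8,11,14-trienoate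
Product: 9 (8Z,11Z,14Z)-icosa-8,11,14-trienoic acid (dihomo-γ-linolenic acid)
Conditions: LiOH, THF/MeOH/H2O, rt, argon; then 1 M HCl to pH 4, 0 °C
Reagents that add atoms: lithium hydroxide, [Li+].[OH-]
Why: Saponification by acyl–oxygen cleavage; hydroxide at room temperature does not conjugate skipped cis alkenes, and exclusion of air prevents autoxidation at C10 and C13.

Step 6
Reactants: 9 (8Z,11Z,14Z)-icosa-8,11,14-trienoic acid
Product: 11 prostaglandin H1 [(13E,15S)-9α,11α-epidioxy-15-hydroxyprost-13-en-1-oic acid], via prostaglandin G1 10 (not isolated)
Conditions: O2-saturated 0.1 M Tris·HCl pH 8.0, ovine prostaglandin endoperoxide H synthase 1 (isomerase-free heme protein, added in portions), hemin (C34H32ClFeN4O4), hydroquinone (1.2 equiv), 24 °C, 2 min; then citric acid to pH 3, Et2O, 0 °C; short silica column at −20 °C; kept as a cold solution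
Reagents that add atoms: dioxygen, O=O (two molecules; three of the four oxygen atoms stay in 11)
Why: Enzymatic radical bis-dioxygenation (the cyclooxygenase reaction): the tyrosyl radical of the cyclooxygenase site, generated through the heme peroxidase cycle, removes the 13-pro-S hydrogen of carboxylate-anchored 9, and the C11–C15 pentadienyl radical takes up dioxygen at C11 on the face opposite to the abstraction. The C11 peroxyl radical closes the 1,2-dioxolane by 5-exo-trig attack on C9 of the C8=C9 alkene, and the resulting C8 radical closes the cyclopentane by 5-exo-trig attack on C12 of the C12=C13 alkene, the two rings together making the 2,3-dioxabicyclo[2.2.1]heptane. The C13–C15 allyl radical left behind is oxygenated at C15, the peroxyl radical takes its hydrogen back from the tyrosine, and the peroxidase site, fed by hydroquinone, reduces the 15-hydroperoxide of 10 to the alcohol of 11 with the 13E alkene in place. C11 (R) is controlled by the channel wall that admits dioxygen only anti to the departing hydrogen; C9 by the bicycle, whose O–O bridge can only span cis; C8 and C12 by the fold of the chain in the channel, which holds the C8 chain on the peroxide face and the C12 chain on the opposite face, where a free radical in solution prefers cis chains; and C15 (S) by the oxygen pocket next to the tyrosine. The step needs abstraction at C13 in preference to the second doubly allylic methylene at C10 and absolute facial control on an achiral substrate; the substrate contributes the free carboxylate, which anchors C1 at the mouth of the channel, and the all-cis 8,11,14 spacing on a C20 chain, which places C13 under the tyrosine and C8 within bonding distance of C12. The closest known reaction type is the same enzyme's conversion of arachidonic acid into the 2-series endoperoxide, and 9 is a natural substrate of equal standing. An isomerase-free enzyme, hemin reconstitution, a phenolic reductant that also slows self-inactivation, a short incubation and a cold acidic extraction are the measures meant to keep 11 from isomerizing to the 9- and 11-ketones.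

Step 7
Reactants: 11 prostaglandin H1
Product: 12 prostaglandin F1α [(13E,15S)-9α,11α,15-trihydroxyprost-13-en-1-oic acid]
Conditions: SnCl2, EtOH, 0 °C to rt, 10 min, applied at once to the cold solution of 11; then EtOAc/aq. citric acid, silica
Reagents that add atoms: none
Why: Two-electron reduction of the dialkyl peroxide by divalent tin, expected to outrun isomerization of the bridge; O–O cleavage touches no carbon, so C9 and C11 keep the configuration set in step 6 and the cis-diol emerges. Any 10 carried along is reduced at both of its peroxide bonds to the same product.

## Compound list

1 | hept-1-yne | CCCCCC#C | starting material
2 | 1,4-dichlorobut-2-yne | ClCC#CCCl | starting material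
3 | hept-1-ynylmagnesium bromide | CCCCCC#C[Mg]Br | intermediate
4 | 1-chloroundeca-2,5-diyne | ClCC#CCC#CCCCCC | intermediate
5 | non-8-ynoic acid | C#CCCCCCCC(=O)O | starting material
6 | methyl non-8-ynoate | C#CCCCCCCC(=O)OC | intermediate
7 | methyl icosa-8,11,14-triynoate | CCCCCC#CCC#CCC#CCCCCCCC(=O)OC | intermediate
8 | methyl (8Z,11Z,14Z)-icosa-8,11,14-trienoate | CCCCC/C=C\C/C=C\C/C=C\CCCCCCC(=O)OC | intermediate
9 | (8Z,11Z,14Z)-icosa-8,11,14-trienoic acid (dihomo-γ-linolenic acid) | CCCCC/C=C\C/C=C\C/C=C\CCCCCCC(=O)O | intermediate
10 | prostaglandin G1, (13E,15S)-9α,11α-epidioxy-15-hydroperoxyprost-13-en-1-oic acid | CCCCC[C@H](OO)/C=C/[C@@H]1[C@@H](CCCCCCC(=O)O)[C@@H]2C[C@H]1OO2 | intermediate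
11 | prostaglandin H1, (13E,15S)-9α,11α-epidioxy-15-hydroxyprost-13-en-1-oic acid | CCCCC[C@H](O)/C=C/[C@@H]1[C@@H](CCCCCCC(=O)O)[C@@H]2C[C@H]1OO2 | intermediate
12 | prostaglandin F1α, (13E,15S)-9α,11α,15-trihydroxyprost-13-en-1-oic acid | CCCCC[C@H](O)/C=C/[C@@H]1[C@@H](CCCCCCC(=O)O)[C@@H](O)C[C@H]1O | target

## Step count and risk

Total step count: 7. Longest linear sequence: 6 steps (steps 1, 3, 4, 5, 6, 7 from hept-1-yne; the branch through step 2 is equally long).

**Step 6 (key step).** Two processes are most likely to go wrong. The enzyme inactivates itself after a limited number of turnovers, so conversion may stall. The endoperoxide may also decay during the minutes between formation and cold extraction, by isomerization to the 9- and 11-oxo hydroxy acids and by fragmentation of the bicycle. The fallback gives up isolating a peroxide. It sets out from 9, which is incubated with a ram seminal vesicle microsomal preparation that retains its endoperoxide isomerase, with glutathione as isomerase cofactor and hydroquinone as reductant. The endoperoxide is then converted in the enzyme system into the stable 9-ketone prostaglandin E1 F1, which can be isolated without haste. Reduction of F1 with excess LiBH(s-Bu)3 in THF at −78 °C should deliver hydride to the face of C9 opposite the C8 chain and the C11 oxygen, and the sequence comes back to the route at 12.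

**Step 7.** Isomerization of the peroxide bridge may compete with reduction while 11 is extracted, concentrated and transferred, before the reductant reaches it. The fallback changes isolation into trapping: SnCl2 in EtOH is added directly to the incubation of 9 at the end of the two minutes, so that the peroxide is reduced as soon as the enzyme is denatured. It sets out from 9 and comes back at 12, with 11 passing only as an unisolated intermediate; it makes no new compound (F0).

**Step 4.** Over-reduction past the alkene stage, incomplete uptake at one of the three alkynes and Z-to-E isomerization on the metal surface may occur side by side, and the resulting esters differ by two hydrogens and separate poorly. The fallback replaces catalytic hydrogenation by stoichiometric syn-hydroboration and protonolysis. It sets out from 7, which is treated with dicyclohexylborane (3.3 equiv, THF, 0 °C) to give the tris(alkenyl)borane methyl (8Z,11Z,14Z)-9,12,15-tris(dicyclohexylboranyl)icosa-8,11,14-trienoate F2 (one regioisomer of the mixture; the position of boron is irrelevant). Protonolysis of the three C–B bonds with acetic acid, with retention, cannot go beyond the alkene stage and comes back to the route at 8.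

**Step 1.** Double substitution of the bis-electrophile, SN2′ attack leading to allenes, and a propargylic chloride too sluggish for step 3 are the likely failures. The fallback builds the electrophile from a mono-functional linchpin. It sets out from 1, which is coupled with 4-chlorobut-2-yn-1-ol (CuI, NaI, K2CO3, DMF, rt) to give undeca-2,5-diyn-1-ol F3. An Appel reaction (CBr4, PPh3, CH2Cl2, 0 °C) converts it into 1-bromoundeca-2,5-diyne F4, which takes the place of 4 in the coupling with 6 under the conditions of step 3 and comes back to the route at 7.

## Further compounds

F1 | step 6 | prostaglandin E1, (13E,15S)-11α,15-dihydroxy-9-oxoprost-13-en-1-oic acid | CCCCC[C@H](O)/C=C/[C@@H]1[C@@H](CCCCCCC(=O)O)C(=O)C[C@H]1O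
F0 | step 7 | none | none
F2 | step 4 | methyl (8Z,11Z,14Z)-9,12,15-tris(dicyclohexylboranyl)icosa-8,11,14-trienoate (representative regioisomer) | CCCCC/C(B(C1CCCCC1)C1CCCCC1)=C\C/C(B(C1CCCCC1)C1CCCCC1)=C\C/C(B(C1CCCCC1)C1CCCCC1)=C\CCCCCCC(=O)OC
F3 | step 1 | undeca-2,5-diyn-1-ol | OCC#CCC#CCCCCC
F4 | step 1 | 1-bromoundeca-2,5-diyne | BrCC#CCC#CCCCCC
A1 | alternative 1 | 3-(acetoxymethyl)-2-(6-methoxycarbonylhexyl)-4-(tert-butyldimethylsilyloxy)cyclopentanone (prostaglandin configuration at C8, C11, C12) | CC(=O)OC[C@@H]1[C@@H](CCCCCCC(=O)OC)C(=O)C[C@H]1O[Si](C)(C)C(C)(C)C
A2 | alternative 1 | methyl 8-[1-acetoxy-3-(tert-butyldimethylsilyloxy)propan-2-yl]-10-diazo-9-oxodecanoate | CC(=O)OC[C@@H](CO[Si](C)(C)C(C)(C)C)[C@@H](CCCCCCC(=O)OC)C(=O)C=[N+]=[N-]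
A3 | alternative 2 | 2-hydroxy-3,3a,6,6a-tetrahydro-2H-cyclopenta[b]furan-5-carbaldehyde (cis-fused bicyclic enal lactol) | O=CC1=C[C@H]2CC(O)O[C@H]2C1
A4 | alternative 2 | butanedial | O=CCCC=O
A5 | alternative 3 | cis-fused bicyclic ethyl acetal with the 3-oxo-2-(trimethylsilyl)octyl chain on C12 and the silyl ether on C11 | CCCCCC(=O)C([Si](C)(C)C)C[C@@H]1[C@@H](CC(OCC)O2)[C@@H]2C[C@H]1O[Si](C)(C)C(C)(C)C
A6 | alternative 3 | cis-4-(tert-butyldimethylsilyloxy)cyclopent-2-enyl 1-ethoxy-2-iodoethyl ether (mixed iodoacetal) | CCOC(CI)O[C@@H]1C=C[C@H](O[Si](C)(C)C(C)(C)C)C1
A7 | alternative 3 | 2-(trimethylsilyl)oct-1-en-3-one | CCCCCC(=O)C(=C)[Si](C)(C)C
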